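**Retrosynthetic overview**
- C40 = C15 (diol end) + C10 + C15 (furanoid end): C11'=C12' (last) and C11=C12 are cut as Horner–Wadsworth–Emmons bonds around a C10 bisphosphonate.
- The strategy rests on the 5',8'-epoxy end group, a 2,5-dihydrofuran (O, C5', C6'=C7', C8') fused to the trimethylcyclohexane. It is the cycloisomer of a 5'-hydroxy-6',7'-allene, and C5' has the same R configuration as C5 of the cis-5,6-diol ring, so one Sharpless epoxide of β-cyclogeraniol feeds both halves.
- Furanoid half: epoxy aldehyde → ethynyl epoxide → anti-SN2' alkenylation (C8'–C9') → allenol → O5'–C8' closure.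
- Diol half: the same epoxy aldehyde → Wharton transposition and ozonolysis (C7 removed) → α-silyloxy ketone → acetylide addition (C6–C7), trans-reduction, oxidation.
- Ring order: both cyclohexanes are bought as β-cyclocitral; the oxirane is made first; the dihydrofuran is closed at the C15 stage, before any polyene exists.

Key step: step 8

Remark: carotenoid numbering is used for positions (C5, C6, C7 … and primed locants for the furanoid half).
Remark: mapping β-cyclogeraniol onto geraniol (where L-(+)-tartrate gives the 2S,3S epoxide) shows that the 5R epoxide needed for both ends requires D-(−)-diethyl tartrate; the route uses that ester.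

**Route**

Step 1
Reactants: 1 β-cyclocitral (2,6,6-trimethylcyclohex-1-ene-1-carbaldehyde)
Product: 2 β-cyclogeraniol ((2,6,6-trimethylcyclohex-1-en-1-yl)methanol)
Conditions: NaBH4, MeOH, 0 °C
Reagents that add atoms: none
Why: Borohydride 1,2-reduction of the hindered enal should give the allylic alcohol needed for directed epoxidation.

Step 2
Reactants: 2 β-cyclogeraniol
Product: 3 [(1R,6R)-2,2,6-trimethyl-7-oxabicyclo[4.1.0]heptan-1-yl]methanol
Conditions: Ti(OiPr)4 (cat.), D-(−)-diethyl tartrate (cat.), t-BuOOH, 4 Å MS, CH2Cl2, −20 °C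
Reagents that add atoms: tert-butyl hydroperoxide, CC(C)(C)OO
Why: Katsuki–Sharpless asymmetric epoxidation, in which the Ti(OiPr)4–tartrate catalyst delivers oxygen to one alkene face of the bound allylic alcohol; with the D-(−)-ester this should set C5 as R (and C6 with it), the configuration required at C5 and C5' of the target.

Step 3
Reactants: 3 [(1R,6R)-2,2,6-trimethyl-7-oxabicyclo[4.1.0]heptan-1-yl]methanol
Product: 4 (1S,6R)-2,2,6-trimethyl-7-oxabicyclo[4.1.0]heptane-1-carbaldehyde
Conditions: Dess–Martin periodinane, NaHCO3, CH2Cl2, 0 °C → rt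
Reagents that add atoms: none
Why: Buffered Dess–Martin oxidation should convert the neopentyl-type primary alcohol into the non-enolisable epoxy aldehyde without opening the oxirane (the descriptor at the ring-fusion carbon changes only through priorities).

Step 4
Reactants: 4 (1S,6R)-2,2,6-trimethyl-7-oxabicyclo[4.1.0]heptane-1-carbaldehyde
Product: 5 (1R,6R)-1-ethynyl-2,2,6-trimethyl-7-oxabicyclo[4.1.0]heptane
Conditions: dimethyl (1-diazo-2-oxopropyl)phosphonate, K2CO3, MeOH, 0 °C → rt
Reagents that add atoms: dimethyl (1-diazo-2-oxopropyl)phosphonate, CC(=O)C(=[N+]=[N-])P(=O)(OC)OC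
Why: Ohira–Bestmann homologation (Seyferth–Gilbert type) should turn the non-enolisable aldehyde into the terminal alkyne under mild carbonate conditions that leave the fully substituted epoxide intact.

Step 5
Reactants: 6 but-2-yn-1-ol
Product: 7 tert-butyl(but-2-yn-1-yloxy)dimethylsilane
Conditions: TBSCl, imidazole, CH2Cl2, 0 °C → rt
Reagents that add atoms: tert-butyldimethylsilyl chloride, CC(C)(C)[Si](C)(C)Cl
Why: Standard silylation protects the primary alcohol for the borylation and the cross-coupling.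

Step 6
Reactants: 7 tert-butyl(but-2-yn-1-yloxy)dimethylsilane
Product: 8 (Z)-tert-butyldimethyl{[3-(4,4,5,5-tetramethyl-1,3,2-dioxaborolan-2-yl)but-2-en-1-yl]oxy}silane
Conditions: CuCl (5 mol %), NaOtBu (10 mol %), Xantphos (5 mol %), B2pin2, MeOH, THF, rt
Reagents that add atoms: bis(pinacolato)diboron, CC1(C)OB(OC1(C)C)B1OC(C)(C)C(C)(C)O1
Why: Copper-catalysed formal hydroboration adds boron and hydrogen syn across the alkyne, with boron on the carbon remote from the oxygenated CH2 (C3), so boron ends trans to the silyloxymethyl group as the E chain geometry at C9'=C10' requires.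

Step 7
Reactants: 5 (1R,6R)-1-ethynyl-2,2,6-trimethyl-7-oxabicyclo[4.1.0]heptane; 8 (Z)-tert-butyldimethyl{[3-(4,4,5,5-tetramethyl-1,3,2-dioxaborolan-2-yl)but-2-en-1-yl]oxy}silane
Product: 9 (1R)-2-[(aR,3E)-5-(tert-butyldimethylsilyloxy)-3-methylpenta-1,3-dien-1-ylidene]-1,3,3-trimethylcyclohexan-1-ol
Conditions: Pd(PPh3)4 (5 mol %), KOH (0.2 equiv), THF–H2O (10:1), 40 °C
Reagents that add atoms: none
Why: Zerovalent palladium attacks the alkyne terminus C8' anti to the breaking C6'–O bond (SN2' oxidative addition), and the allenylpalladium formed transmetalates with the alkenylboronate and eliminates reductively with retention (Suzuki–Miyaura-type coupling of a propargylic epoxide), so C8'–C9' forms with C9' anti and H syn to the former C6'–O bond and the allene axis is fixed by the epoxide.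

Step 8
Reactants: 9 (1R)-2-[(aR,3E)-5-(tert-butyldimethylsilyloxy)-3-methylpenta-1,3-dien-1-ylidene]-1,3,3-trimethylcyclohexan-1-ol
Product: 10 tert-butyldimethyl{[(2E)-3-[(2S,7aR)-4,4,7a-trimethyl-2,4,5,6,7,7a-hexahydro-1-benzofuran-2-yl]but-2-en-1-yl]oxy}silane
Conditions: Ph3PAuCl (5 mol %), AgBF4 (5 mol %), 2,6-di-tert-butylpyridine (10 mol %), THF, −20 → 0 °C, dark
Reagents that add atoms: none
Why: The cationic Ph3PAu+ fragment (monovalent gold) binds the C7'=C8' π bond of the allene, which lies in the plane of C5', C6' and C7', on the side remote from O5'; the tertiary hydroxyl then adds to C8' anti to the metal and protodeauration of the C7' vinylgold releases the catalyst. The closest known reaction type is the gold- or silver-catalysed cycloisomerisation of α-hydroxyallenes to 2,5-dihydrofurans with axis-to-centre chirality transfer. The ring O–C5'–C6'=C7'–C8' closes by 5-endo attack of oxygen on the distal allene carbon, forming the O5'–C8' bond. The only new stereocentre, C8', is controlled by the allene axis: because the attack is in-plane, H and C9' keep their faces, and C9', placed anti to the former C6'–O bond in step 7, should end cis to the C5' methyl, that is 8'S. The step needs stereospecific anti addition without ionisation of the doubly allylic C8'–O bond; this is secured by the single allene diastereomer, the hydroxyl held next to the allene on a fully substituted ring carbon, the absence of any other nucleophile or polyene at the C15 stage, and a phosphine-ligated, pyridine-buffered catalyst in THF at low temperature.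

Step 9
Reactants: 10 tert-butyldimethyl{[(2E)-3-[(2S,7aR)-4,4,7a-trimethyl-2,4,5,6,7,7a-hexahydro-1-benzofuran-2-yl]but-2-en-1-yl]oxy}silane
Product: 11 (2E)-3-[(2S,7aR)-4,4,7a-trimethyl-2,4,5,6,7,7a-hexahydro-1-benzofuran-2-yl]but-2-en-1-ol
Conditions: Bu4NF, THF, 0 °C
Reagents that add atoms: none
Why: Fluoride desilylation is non-acidic and should leave the acid-labile doubly allylic ether at C8' untouched.

Step 10
Reactants: 11 (2E)-3-[(2S,7aR)-4,4,7a-trimethyl-2,4,5,6,7,7a-hexahydro-1-benzofuran-2-yl]but-2-en-1-ol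
Product: 12 (2E)-3-[(2S,7aR)-4,4,7a-trimethyl-2,4,5,6,7,7a-hexahydro-1-benzofuran-2-yl]but-2-enal
Conditions: MnO2, CH2Cl2, rt
Reagents that add atoms: none
Why: Activated MnO2 oxidises the primary allylic alcohol selectively under neutral conditions, keeping the 9'E geometry and the C8' centre.

Step 11
Reactants: 4 (1S,6R)-2,2,6-trimethyl-7-oxabicyclo[4.1.0]heptane-1-carbaldehyde
Product: 14 (1R)-1,3,3-trimethyl-2-methylidenecyclohexan-1-ol, via epoxy hydrazone 13 (not isolated)
Conditions: N2H4·H2O, AcOH (cat.), MeOH, 0 °C → rt, N2 atmosphere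
Reagents that add atoms: none
Why: Wharton transposition: the hydrazone of the α,β-epoxy aldehyde opens the oxirane and loses nitrogen, turning the aldehyde carbon into an exocyclic methylidene while the C5–O bond and its R configuration are untouched.

Step 12
Reactants: 14 (1R)-1,3,3-trimethyl-2-methylidenecyclohexan-1-ol
Product: 16 (2R)-2-hydroxy-2,6,6-trimethylcyclohexan-1-one, via ozonide 15 (not isolated)
Conditions: O3, CH2Cl2, −78 °C; then Me2S, −78 °C → rt
Reagents that add atoms: ozone, [O-][O+]=O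
Why: Ozonolysis with reductive work-up excises the methylidene carbon (C7) and should leave the non-enolisable α-hydroxy ketone.

Step 13
Reactants: 16 (2R)-2-hydroxy-2,6,6-trimethylcyclohexan-1-one
Product: 17 (2R)-2,6,6-trimethyl-2-(trimethylsilyloxy)cyclohexan-1-one
Conditions: TMSOTf, 2,6-lutidine, CH2Cl2, −78 → 0 °C
Reagents that add atoms: trimethylsilyl trifluoromethanesulfonate, C[Si](C)(C)OS(=O)(=O)C(F)(F)F
Why: Silylation with the triflate caps the hindered tertiary hydroxyl as a poorly chelating ether, and the ketone, lacking α-hydrogens, cannot form a silyl enol ether.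

Step 14
Reactants: 17 (2R)-2,6,6-trimethyl-2-(trimethylsilyloxy)cyclohexan-1-one; 18 (2E)-3-methylpent-2-en-4-yn-1-ol
Product: 21 (1R,2R)-1-[(3E)-5-hydroxy-3-methylpent-3-en-1-yn-1-yl]-2,6,6-trimethylcyclohexane-1,2-diol, via dilithio enynol 19 (not isolated), via silyl ether adduct 20 (not isolated)
Conditions: 18, n-BuLi (2 equiv), THF, −78 → −20 °C; 17, −78 → 0 °C; H2O; then Bu4NF, THF, 0 °C
Reagents that add atoms: none
Why: Acetylide addition to the non-enolisable α-silyloxy ketone without chelation should follow the Felkin–Anh (polar) model, the slim nucleophile entering axially anti to the axial C5–OSiMe3 bond so that the new C6 hydroxyl is cis to the C5 oxygen; desilylation in the same operation makes any silyl shift between the vicinal oxygens irrelevant.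

Step 15
Reactants: 21 (1R,2R)-1-[(3E)-5-hydroxy-3-methylpent-3-en-1-yn-1-yl]-2,6,6-trimethylcyclohexane-1,2-diol
Product: 22 (1S,2R)-1-[(1E,3E)-5-hydroxy-3-methylpenta-1,3-dien-1-yl]-2,6,6-trimethylcyclohexane-1,2-diol
Conditions: NaAlH2(OCH2CH2OCH3)2 (excess), THF, 0 °C → rt; aq KNaC4H4O6
Reagents that add atoms: none
Why: Hydroxyl-directed trans-hydroalumination of the propargylic alkyne through the C6 alkoxyaluminate, followed by protonolysis, should give the 7E alkene (the C6 descriptor changes only through priorities).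

Step 16
Reactants: 22 (1S,2R)-1-[(1E,3E)-5-hydroxy-3-methylpenta-1,3-dien-1-yl]-2,6,6-trimethylcyclohexane-1,2-diol
Product: 23 (2E,4E)-5-[(1S,2R)-1,2-dihydroxy-2,6,6-trimethylcyclohexyl]-3-methylpenta-2,4-dienal
Conditions: MnO2, CH2Cl2, rt
Reagents that add atoms: none
Why: MnO2 oxidises only the primary allylic alcohol; the two tertiary hydroxyls cannot be oxidised.

Step 17
Reactants: 23 (2E,4E)-5-[(1S,2R)-1,2-dihydroxy-2,6,6-trimethylcyclohexyl]-3-methylpenta-2,4-dienal
Product: 24 (2E,4E)-3-methyl-5-[(1S,2R)-2,6,6-trimethyl-1,2-bis(trimethylsilyloxy)cyclohexyl]penta-2,4-dienal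
Conditions: TMSOTf (2.5 equiv), 2,6-lutidine, CH2Cl2, −78 °C
Reagents that add atoms: trimethylsilyl trifluoromethanesulfonate, C[Si](C)(C)OS(=O)(=O)C(F)(F)F
Why: Low-temperature silylation with the triflate and a hindered pyridine caps both congested tertiary hydroxyls faster than the enal can be enolised, so no alkoxide is present in the olefinations.

Step 18
Reactants: 25 (2E,4E,6E)-2,7-dimethylocta-2,4,6-trienedial
Product: 26 (2E,4E,6E)-2,7-dimethylocta-2,4,6-triene-1,8-diol
Conditions: NaBH4, MeOH–THF, 0 °C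
Reagents that add atoms: none
Why: 1,2-Reduction of both formyl groups of the trienedial gives the bis-allylic diol with the triene geometry unchanged.

Step 19
Reactants: 26 (2E,4E,6E)-2,7-dimethylocta-2,4,6-triene-1,8-diol
Product: 27 (2E,4E,6E)-1,8-dibromo-2,7-dimethylocta-2,4,6-triene
Conditions: PBr3, pyridine (cat.), Et2O, −10 °C, dark; used crude
Reagents that add atoms: phosphorus tribromide, BrP(Br)Br
Why: PBr3 converts the primary allylic alcohols into bromides by substitution at the unhindered CH2 termini.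

Step 20
Reactants: 27 (2E,4E,6E)-1,8-dibromo-2,7-dimethylocta-2,4,6-triene
Product: 28 tetraethyl [(2E,4E,6E)-2,7-dimethylocta-2,4,6-triene-1,8-diyl]bis(phosphonate)
Conditions: P(OEt)3, 120 °C
Reagents that add atoms: triethyl phosphite, CCOP(OCC)OCC
Why: Twofold Michaelis–Arbuzov reaction at the primary allylic bromides gives the C10 bisphosphonate.

Step 21
Reactants: 24 (2E,4E)-3-methyl-5-[(1S,2R)-2,6,6-trimethyl-1,2-bis(trimethylsilyloxy)cyclohexyl]penta-2,4-dienal; 28 tetraethyl [(2E,4E,6E)-2,7-dimethylocta-2,4,6-triene-1,8-diyl]bis(phosphonate)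
Product: 29 diethyl [(2E,4E,6E,8E,10E,12E)-2,7,11-trimethyl-13-[(1S,2R)-2,6,6-trimethyl-1,2-bis(trimethylsilyloxy)cyclohexyl]trideca-2,4,6,8,10,12-hexaen-1-yl]phosphonate
Conditions: 28 (3 equiv), KOtBu (1 equiv), THF, −30 °C; then 24, −30 °C → rt, dim light
Reagents that add atoms: none
Why: Horner–Wadsworth–Emmons olefination with the mono-anion of the bisphosphonate, held in excess so that only one end reacts, forms C11=C12 with the E preference of allylic phosphonate anions and keeps the second phosphonate for the last coupling.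

Step 22
Reactants: 12 (2E)-3-[(2S,7aR)-4,4,7a-trimethyl-2,4,5,6,7,7a-hexahydro-1-benzofuran-2-yl]but-2-enal; 29 diethyl [(2E,4E,6E,8E,10E,12E)-2,7,11-trimethyl-13-[(1S,2R)-2,6,6-trimethyl-1,2-bis(trimethylsilyloxy)cyclohexyl]trideca-2,4,6,8,10,12-hexaen-1-yl]phosphonate
Product: 31 target (5R,6S,5'R,8'S)-5',8'-epoxy-5,6,5',8'-tetrahydro-β,β-carotene-5,6-diol (CNP0378030.2), via bis-silyl carotenoid 30 (not isolated)
Conditions: 29, KOtBu (1.05 equiv), THF, −40 °C; then 12, −40 → 0 °C; then Bu4NF, 0 °C; pH 7 buffer; argon, dim light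
Reagents that add atoms: none
Why: Horner–Wadsworth–Emmons olefination of the enal by the preformed potassium salt of the polyenyl phosphonate forms C11'=C12' with E preference, the stoichiometric cold anion leaving the γ-hydrogen at C8' alone, and fluoride then removes both tertiary trimethylsilyl ethers without acid, which the C8'–O bond would not tolerate.

**Compound list**

1 | β-cyclocitral | CC1=C(C=O)C(C)(C)CCC1 | starting material
2 | β-cyclogeraniol | CC1=C(CO)C(C)(C)CCC1 | intermediate
3 | [(1R,6R)-2,2,6-trimethyl-7-oxabicyclo[4.1.0]heptan-1-yl]methanol | OC[C@]12C(C)(C)CCC[C@@]1(C)O2 | intermediate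
4 | (1S,6R)-2,2,6-trimethyl-7-oxabicyclo[4.1.0]heptane-1-carbaldehyde | O=C[C@]12C(C)(C)CCC[C@@]1(C)O2 | intermediate
5 | (1R,6R)-1-ethynyl-2,2,6-trimethyl-7-oxabicyclo[4.1.0]heptane | C#C[C@]12C(C)(C)CCC[C@@]1(C)O2 | intermediate
6 | but-2-yn-1-ol | CC#CCO | starting material
7 | tert-butyl(but-2-yn-1-yloxy)dimethylsilane | CC#CCO[Si](C)(C)C(C)(C)C | intermediate
8 | (Z)-tert-butyldimethyl{[3-(4,4,5,5-tetramethyl-1,3,2-dioxaborolan-2-yl)but-2-en-1-yl]oxy}silane | C/C(B1OC(C)(C)C(C)(C)O1)=C\CO[Si](C)(C)C(C)(C)C | intermediate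
9 | (1R)-2-[(aR,3E)-5-(tert-butyldimethylsilyloxy)-3-methylpenta-1,3-dien-1-ylidene]-1,3,3-trimethylcyclohexan-1-ol (C15 vinylallenol, C9' on the face opposite to the hydroxyl) | C/C(=C\CO[Si](C)(C)C(C)(C)C)C([H])=[C@@]=C1C(C)(C)CCC[C@@]1(C)O | intermediate
10 | tert-butyldimethyl{[(2E)-3-[(2S,7aR)-4,4,7a-trimethyl-2,4,5,6,7,7a-hexahydro-1-benzofuran-2-yl]but-2-en-1-yl]oxy}silane | C/C(=C\CO[Si](C)(C)C(C)(C)C)[C@@H]1C=C2C(C)(C)CCC[C@@]2(C)O1 | intermediate
11 | (2E)-3-[(2S,7aR)-4,4,7a-trimethyl-2,4,5,6,7,7a-hexahydro-1-benzofuran-2-yl]but-2-en-1-ol | C/C(=C\CO)[C@@H]1C=C2C(C)(C)CCC[C@@]2(C)O1 | intermediate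
12 | (2E)-3-[(2S,7aR)-4,4,7a-trimethyl-2,4,5,6,7,7a-hexahydro-1-benzofuran-2-yl]but-2-enal | C/C(=C\C=O)[C@@H]1C=C2C(C)(C)CCC[C@@]2(C)O1 | intermediate
13 | hydrazone of epoxy aldehyde 4 | NN=C[C@]12C(C)(C)CCC[C@@]1(C)O2 | intermediate (not isolated)
14 | (1R)-1,3,3-trimethyl-2-methylidenecyclohexan-1-ol | C=C1C(C)(C)CCC[C@@]1(C)O | intermediate
15 | spiro-1,2,4-trioxolane (ozonide) of 14 | C1OC2(OO1)C(C)(C)CCC[C@@]2(C)O | intermediate (not isolated)
16 | (2R)-2-hydroxy-2,6,6-trimethylcyclohexan-1-one | O=C1C(C)(C)CCC[C@@]1(C)O | intermediate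
17 | (2R)-2,6,6-trimethyl-2-(trimethylsilyloxy)cyclohexan-1-one | O=C1C(C)(C)CCC[C@@]1(C)O[Si](C)(C)C | intermediate
18 | (2E)-3-methylpent-2-en-4-yn-1-ol | C#C/C(C)=C/CO | starting material
19 | dilithio derivative of 18 (lithium alkoxide and lithium acetylide) | [Li]C#C/C(C)=C/CO[Li] | intermediate (not isolated)
20 | (2E)-5-[(1R,2R)-1-hydroxy-2,6,6-trimethyl-2-(trimethylsilyloxy)cyclohexyl]-3-methylpent-2-en-4-yn-1-ol | OC/C=C(C)/C#C[C@]1(O)C(C)(C)CCC[C@@]1(C)O[Si](C)(C)C | intermediate (not isolated)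
21 | (1R,2R)-1-[(3E)-5-hydroxy-3-methylpent-3-en-1-yn-1-yl]-2,6,6-trimethylcyclohexane-1,2-diol | OC/C=C(C)/C#C[C@]1(O)C(C)(C)CCC[C@@]1(C)O | intermediate
22 | (1S,2R)-1-[(1E,3E)-5-hydroxy-3-methylpenta-1,3-dien-1-yl]-2,6,6-trimethylcyclohexane-1,2-diol | OC/C=C(C)/C=C/[C@]1(O)C(C)(C)CCC[C@@]1(C)O | intermediate
23 | (2E,4E)-5-[(1S,2R)-1,2-dihydroxy-2,6,6-trimethylcyclohexyl]-3-methylpenta-2,4-dienal | O=C/C=C(C)/C=C/[C@]1(O)C(C)(C)CCC[C@@]1(C)O | intermediate
24 | (2E,4E)-3-methyl-5-[(1S,2R)-2,6,6-trimethyl-1,2-bis(trimethylsilyloxy)cyclohexyl]penta-2,4-dienal | O=C/C=C(C)/C=C/[C@]1(O[Si](C)(C)C)C(C)(C)CCC[C@@]1(C)O[Si](C)(C)C | intermediate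
25 | (2E,4E,6E)-2,7-dimethylocta-2,4,6-trienedial | O=C/C(C)=C/C=C/C=C(C)/C=O | starting material
26 | (2E,4E,6E)-2,7-dimethylocta-2,4,6-triene-1,8-diol | OC/C(C)=C/C=C/C=C(C)/CO | intermediate
27 | (2E,4E,6E)-1,8-dibromo-2,7-dimethylocta-2,4,6-triene | BrC/C(C)=C/C=C/C=C(C)/CBr | intermediate
28 | tetraethyl [(2E,4E,6E)-2,7-dimethylocta-2,4,6-triene-1,8-diyl]bis(phosphonate) | CCOP(=O)(OCC)C/C(C)=C/C=C/C=C(C)/CP(=O)(OCC)OCC | intermediate
29 | diethyl [(2E,4E,6E,8E,10E,12E)-2,7,11-trimethyl-13-[(1S,2R)-2,6,6-trimethyl-1,2-bis(trimethylsilyloxy)cyclohexyl]trideca-2,4,6,8,10,12-hexaen-1-yl]phosphonate | CCOP(=O)(OCC)C/C(C)=C/C=C/C=C(C)/C=C/C=C(C)/C=C/[C@]1(O[Si](C)(C)C)C(C)(C)CCC[C@@]1(C)O[Si](C)(C)C | intermediate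
30 | 5,6-bis(trimethylsilyl) ether of the target | CC(/C=C/C=C(C)/C=C/[C@]1(O[Si](C)(C)C)C(C)(C)CCC[C@@]1(C)O[Si](C)(C)C)=C\C=C\C=C(C)\C=C\C=C(/C)[C@@H]1C=C2C(C)(C)CCC[C@@]2(C)O1 | intermediate (not isolated)
31 | (5R,6S,5'R,8'S)-5',8'-epoxy-5,6,5',8'-tetrahydro-β,β-carotene-5,6-diol (CNP0378030.2) | CC(/C=C/C=C(C)/C=C/[C@]1(O)C(C)(C)CCC[C@@]1(C)O)=C\C=C\C=C(C)\C=C\C=C(/C)[C@@H]1C=C2C(C)(C)CCC[C@@]2(C)O1 | target

**Totals**

Total step count: 22.
Longest linear sequence: 12 steps (1 → 2 → 3 → 4 → 14 → 16 → 17 → 21 → 22 → 23 → 24 → 29 → 31; steps 1, 2, 3, 11, 12, 13, 14, 15, 16, 17, 21, 22).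

**Steps most likely to fail**

1. Step 8 (allenol cycloisomerisation). The risk is erosion of the axis-to-centre transfer: the Lewis-acidic metal may ionise the doubly allylic C8'–O bond of the product (or pass through an allyl-cation-like intermediate stabilised by the C9'=C10' alkene), epimerising C8'; AgNO3 in acetone is the milder catalyst variant. If this persists, the fallback changes from metal catalysis to halocyclisation followed by reduction, setting out from 9 and coming back at 10. Allenol 9 would be treated with N-iodosuccinimide and NaHCO3 in CH2Cl2 at −20 °C; the iodonium-induced 5-endo closure follows the same anti course and should give tert-butyl{[(2E)-3-[(2R,7aR)-3-iodo-4,4,7a-trimethyl-2,4,5,6,7,7a-hexahydro-1-benzofuran-2-yl]but-2-en-1-yl]oxy}dimethylsilane F1 (same spatial arrangement as 10, iodine on C7'), in which the iodine also disfavours ionisation at C8'. Reduction of the vinyl iodide with Bu3SnH and Pd(PPh3)4 (cat.) in THF should then return 10.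

2. Step 7 (anti-SN2' alkenylation). The risk is slow transmetalation of the trisubstituted alkenyl pinacol boronate, during which the allenylpalladium intermediate may isomerise or decompose, with loss of the anti relationship or of material. The fallback gives up the allene and uses the classical epoxide-to-furanoid rearrangement, setting out from 4 and coming back at 10 (it bypasses step 8 as well, at the price of an uncontrolled C8'). Aldehyde 4 would be olefinated with triethyl 3-methyl-4-phosphonobut-2-enoate and NaH in THF to ethyl (2E,4E)-3-methyl-5-[(1S,6R)-2,2,6-trimethyl-7-oxabicyclo[4.1.0]heptan-1-yl]penta-2,4-dienoate F2. Reduction with i-Bu2AlH at −78 °C would give (2E,4E)-3-methyl-5-[(1S,6R)-2,2,6-trimethyl-7-oxabicyclo[4.1.0]heptan-1-yl]penta-2,4-dien-1-ol F3, and silylation with TBSCl and imidazole its tert-butyldimethylsilyl ether F4. Brief exposure of F4 to a trace of acid (pyridinium p-toluenesulfonate in CH2Cl2) should open the oxirane at C6 and let O5 close onto C8, giving 10 together with its C8' epimer, tert-butyldimethyl{[(2E)-3-[(2R,7aR)-4,4,7a-trimethyl-2,4,5,6,7,7a-hexahydro-1-benzofuran-2-yl]but-2-en-1-yl]oxy}silane F5, to be separated by chromatography.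

3. Step 14 (acetylide addition). The risk is poor facial selectivity at the congested carbonyl (partial lithium chelation by the α-oxygen, or equatorial attack), which would give the trans-diol, or low conversion. The fallback sets C6 by hydroxyl-directed dihydroxylation instead of carbonyl addition, setting out from 14 and coming back at 24. Allylic alcohol 14 would be dihydroxylated with OsO4·TMEDA in CH2Cl2 at −78 °C (hydrogen-bond-directed delivery syn to the tertiary hydroxyl, osmate ester released with ethylenediamine) to (1R,2R)-1-(hydroxymethyl)-2,6,6-trimethylcyclohexane-1,2-diol F6. Parikh–Doering oxidation (SO3·pyridine, DMSO, Et3N) of the primary alcohol would give (1S,2R)-1,2-dihydroxy-2,6,6-trimethylcyclohexane-1-carbaldehyde F7, and TMSOTf with 2,6-lutidine its bis(trimethylsilyl) ether, (1S,2R)-2,6,6-trimethyl-1,2-bis(trimethylsilyloxy)cyclohexane-1-carbaldehyde F8. Horner–Wadsworth–Emmons reaction of F8 with diethyl [(2E)-3-cyano-2-methylprop-2-en-1-yl]phosphonate and NaH would form C7=C8 and give (2E,4E)-3-methyl-5-[(1S,2R)-2,6,6-trimethyl-1,2-bis(trimethylsilyloxy)cyclohexyl]penta-2,4-dienenitrile F9. Reduction of the nitrile with i-Bu2AlH at −78 °C and mild hydrolysis of the imine should give 24.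

**Further compounds**

F1 | step 8 | tert-butyl{[(2E)-3-[(2R,7aR)-3-iodo-4,4,7a-trimethyl-2,4,5,6,7,7a-hexahydro-1-benzofuran-2-yl]but-2-en-1-yl]oxy}dimethylsilane | C/C(=C\CO[Si](C)(C)C(C)(C)C)[C@@H]1C(I)=C2C(C)(C)CCC[C@@]2(C)O1
F2 | step 7 | ethyl (2E,4E)-3-methyl-5-[(1S,6R)-2,2,6-trimethyl-7-oxabicyclo[4.1.0]heptan-1-yl]penta-2,4-dienoate | CCOC(=O)/C=C(C)/C=C/[C@]12C(C)(C)CCC[C@@]1(C)O2
F3 | step 7 | (2E,4E)-3-methyl-5-[(1S,6R)-2,2,6-trimethyl-7-oxabicyclo[4.1.0]heptan-1-yl]penta-2,4-dien-1-ol | OC/C=C(C)/C=C/[C@]12C(C)(C)CCC[C@@]1(C)O2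
F4 | step 7 | tert-butyldimethyl{[(2E,4E)-3-methyl-5-[(1S,6R)-2,2,6-trimethyl-7-oxabicyclo[4.1.0]heptan-1-yl]penta-2,4-dien-1-yl]oxy}silane | CC(C)(C)[Si](C)(C)OC/C=C(C)/C=C/[C@]12C(C)(C)CCC[C@@]1(C)O2
F5 | step 7 | tert-butyldimethyl{[(2E)-3-[(2R,7aR)-4,4,7a-trimethyl-2,4,5,6,7,7a-hexahydro-1-benzofuran-2-yl]but-2-en-1-yl]oxy}silane (C8' epimer of 10) | C/C(=C\CO[Si](C)(C)C(C)(C)C)[C@H]1C=C2C(C)(C)CCC[C@@]2(C)O1
F6 | step 14 | (1R,2R)-1-(hydroxymethyl)-2,6,6-trimethylcyclohexane-1,2-diol | OC[C@]1(O)C(C)(C)CCC[C@@]1(C)O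
F7 | step 14 | (1S,2R)-1,2-dihydroxy-2,6,6-trimethylcyclohexane-1-carbaldehyde | O=C[C@]1(O)C(C)(C)CCC[C@@]1(C)O
F8 | step 14 | (1S,2R)-2,6,6-trimethyl-1,2-bis(trimethylsilyloxy)cyclohexane-1-carbaldehyde | O=C[C@]1(O[Si](C)(C)C)C(C)(C)CCC[C@@]1(C)O[Si](C)(C)C
F9 | step 14 | (2E,4E)-3-methyl-5-[(1S,2R)-2,6,6-trimethyl-1,2-bis(trimethylsilyloxy)cyclohexyl]penta-2,4-dienenitrile | N#C/C=C(C)/C=C/[C@]1(O[Si](C)(C)C)C(C)(C)CCC[C@@]1(C)O[Si](C)(C)C
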